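**Plan**

- Cuts: the chalcone Cα=Cβ bond (Claisen–Schmidt); the aryl C1'–C(=O) bond (ortho-lithiation of a 2-alkyl-5-methoxyresorcinol bis-ether whose two open ring positions are equivalent); the isopropenyl C–CH3 and C=CH2 bonds (both grown from one lactone carbonyl); and the lavandulyl C1''–C2'' bond together with a temporary aryl O–C(=O) tether.
- Enabling feature: the phenol oxygen ortho to the benzylic carbon C1'' lets the A ring be dearomatised to an o-quinone methide (O=C–C=CH2), and the stereocentre C2'' sits α to C3'', a latent acyl carbon. O, C1'', C2'' and C3'' therefore map onto O1, C4, C3 and C2 of a 3,4-dihydrocoumarin.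
- Forward order: trihydroxybenzaldehyde → sulfone (quinone methide precursor); carbene-catalysed [4+2] with racemic 2-chloro-5-methylhex-4-enal closes the lactone ring; the lactone is unravelled to the isopropenyl group and a phenol; acetylation, aldol condensation and MOM removal follow.
- Stereochemistry: the single stereocentre comes from catalyst control of the enolate face in step 6, which is stereoconvergent on the racemic chloroaldehyde; later steps avoid enolising that centre.

Key step: step 6

Remark: the antipode of the aminoindanol-derived triazolium catalyst that gives (3R)-12 is to be fixed in a pilot run by correlation; both antipodes are accessible from the two enantiomers of cis-1-amino-2-indanol.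

**Route**

Step 1
Reactants: 1 2,4,6-trihydroxybenzaldehyde
Product: 2 2,6-dihydroxy-4-methoxybenzaldehyde
Conditions: Me2SO4 (1.0 equiv), K2CO3 (1.0 equiv), acetone, rt
Reagents that add atoms: dimethyl sulfate COS(=O)(=O)OC
Why: Williamson O-methylation should go to the 4-OH, which is the most acidic and the only one not hydrogen-bonded to the formyl group, as in the known 4-O-methylation of phloroacylphenones.

Step 2
Reactants: 2 2,6-dihydroxy-4-methoxybenzaldehyde
Product: 3 2-hydroxy-4-methoxy-6-(methoxymethoxy)benzaldehyde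
Conditions: MOMCl (1.05 equiv), i-Pr2NEt, CH2Cl2, 0 °C to rt
Reagents that add atoms: chloromethyl methyl ether COCCl
Why: Mono-acetalisation (MOM protection) should stop after one of the two equivalent hydroxyls, because the remaining one is then locked in a strong chelate with the aldehyde.

Step 3
Reactants: 3 2-hydroxy-4-methoxy-6-(methoxymethoxy)benzaldehyde
Product: 5 5-methoxy-3-(methoxymethoxy)-2-{[(4-methylphenyl)sulfonyl]methyl}phenol, via salicyl alcohol 4 (not isolated)
Conditions: NaBH4, MeOH/THF, 0 °C; then TolSO2Na (3 equiv), AcOH/H2O, rt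
Reagents that add atoms: sodium p-toluenesulfinate Cc1ccc(S(=O)[O-])cc1.[Na+]
Why: Borohydride reduction gives the electron-rich o-hydroxybenzyl alcohol, which should ionise under weak acid and be captured at sulfur by excess sulfinate (SN1/quinone-methide trapping) to give a bench-stable sulfone.

Step 4
Reactants: 6 2-methylbut-3-en-2-ol; 7 ethyl vinyl ether
Product: 9 5-methylhex-4-enal, via allyl vinyl ether 8 (not isolated)
Conditions: H3PO4 (cat.), excess 7, sealed vessel, 150 °C
Reagents that add atoms: none
Why: Acid-catalysed vinyl ether exchange followed by Claisen rearrangement of the tertiary allyl vinyl ether should deliver the γ,δ-unsaturated aldehyde with the trisubstituted alkene in place.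

Step 5
Reactants: 9 5-methylhex-4-enal
Product: 10 (2RS)-2-chloro-5-methylhex-4-enal
Conditions: NCS (1.05 equiv), DL-proline (10 mol %), CH2Cl2, 0 °C; used crude
Reagents that add atoms: N-chlorosuccinimide O=C1CCC(=O)N1Cl
Why: Enamine-mediated α-chlorination of the aldehyde should be much faster than attack of NCS on the trisubstituted alkene; the racemate suffices because this centre is erased in step 6.

Step 6
Reactants: 5 5-methoxy-3-(methoxymethoxy)-2-{[(4-methylphenyl)sulfonyl]methyl}phenol; 10 (2RS)-2-chloro-5-methylhex-4-enal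
Product: 12 (3R)-7-methoxy-5-(methoxymethoxy)-3-(3-methylbut-2-en-1-yl)-3,4-dihydro-2H-chromen-2-one, via o-quinone methide 11 (not isolated)
Conditions: aminoindanol-derived N-mesityl triazolium chloride (10 mol %), powdered K2CO3 (3 equiv), 4 Å MS, toluene/CH2Cl2, 0 °C to rt, 10 added over 6 h
Reagents that add atoms: none
Why: Carbonate triggers 1,4-elimination of sulfinate from 5, which dearomatises the ring to the o-quinone methide 11 (heterodiene O=C–C=CH2), while the carbene adds to racemic 10 and expels chloride to give a catalyst-bound (Z)-azolium enolate in which the chlorine-bearing centre is erased, so both enantiomers of 10 converge on one intermediate. The enolate α-carbon adds to the unsubstituted exocyclic CH2 of 11 with rearomatisation, and the phenoxide is then acylated by the acyl azolium, releasing the carbene; the closest known reaction type is the carbene-catalysed azolium-enolate formal [4+2] (hetero-Diels–Alder-type) annulation of α-chloroaldehydes with oxodienes and with o-quinone methides generated in situ, which gives 3-substituted dihydrocoumarins. The six-membered lactone ring closes by intermolecular Michael C–C bond formation followed by intramolecular O-acylation (6-exo-trig lactonisation). C3 is the only new stereocentre and is set by the aminoindanol backbone of the triazolium, which blocks one face of the enolate; because the electrophilic terminus is a CH2 group, enolate facial selectivity alone decides the configuration. The step needs C-alkylation and lactonisation to outrun O-acylation of the free phenol and self-condensation of 11; slow addition of 10, the heterogeneous base and reversible re-addition of sulfinate (which keeps free 11 low) should secure this, and the MOM group on the second oxygen keeps 11 neutral and electrophilic and makes the lactone oxygen unambiguous.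

Step 7
Reactants: 12 (3R)-7-methoxy-5-(methoxymethoxy)-3-(3-methylbut-2-en-1-yl)-3,4-dihydro-2H-chromen-2-one
Product: 13 (2R)-2-{[2-hydroxy-4-methoxy-6-(methoxymethoxy)phenyl]methyl}-N-methoxy-N,5-dimethylhex-4-enamide
Conditions: MeNH(OMe)·HCl, AlMe3, CH2Cl2, 0 °C to rt; Rochelle salt work-up
Reagents that add atoms: N,O-dimethylhydroxylamine hydrochloride CNOC.Cl
Why: Weinreb aminolysis of the activated aryl ester by the weakly basic aluminium amide should open the lactone and free the phenol without enolising the α-centre.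

Step 8
Reactants: 13 (2R)-2-{[2-hydroxy-4-methoxy-6-(methoxymethoxy)phenyl]methyl}-N-methoxy-N,5-dimethylhex-4-enamide
Product: 14 (2R)-N-methoxy-2-{[4-methoxy-2,6-bis(methoxymethoxy)phenyl]methyl}-N,5-dimethylhex-4-enamide
Conditions: MOMCl, i-Pr2NEt, CH2Cl2, 0 °C to rt
Reagents that add atoms: chloromethyl methyl ether COCCl
Why: MOM protection of the non-chelated phenol blocks relactonisation and restores the symmetric bis-MOM ring needed for the later directed metalation.

Step 9
Reactants: 14 (2R)-N-methoxy-2-{[4-methoxy-2,6-bis(methoxymethoxy)phenyl]methyl}-N,5-dimethylhex-4-enamide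
Product: 15 (3R)-3-{[4-methoxy-2,6-bis(methoxymethoxy)phenyl]methyl}-6-methylhept-5-en-2-one
Conditions: MeMgBr, THF, 0 °C; cold NH4Cl quench
Reagents that add atoms: methylmagnesium bromide C[Mg]Br
Why: Weinreb ketone synthesis should stop at the methyl ketone through the stable magnesium chelate, and the ketone is released only on cold quench so the α-centre is not exposed to base.

Step 10
Reactants: 15 (3R)-3-{[4-methoxy-2,6-bis(methoxymethoxy)phenyl]methyl}-6-methylhept-5-en-2-one
Product: 16 5-methoxy-1,3-bis(methoxymethoxy)-2-[(2R)-5-methyl-2-(prop-1-en-2-yl)hex-4-en-1-yl]benzene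
Conditions: Ph3PCH3Br, KOt-Bu, THF, 0 °C; 15 added to the ylide at −20 °C, then to rt
Reagents that add atoms: methyltriphenylphosphonium bromide C[P+](c1ccccc1)(c1ccccc1)c1ccccc1.[Br-]
Why: Wittig methylenation turns the former lactone carbonyl into the isopropenyl group; inverse addition to a slight excess of ylide at low temperature should keep enolisation of the α-branched ketone below the rate of olefination.

Step 11
Reactants: 16 5-methoxy-1,3-bis(methoxymethoxy)-2-[(2R)-5-methyl-2-(prop-1-en-2-yl)hex-4-en-1-yl]benzene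
Product: 18 1-{6-methoxy-2,4-bis(methoxymethoxy)-3-[(2R)-5-methyl-2-(prop-1-en-2-yl)hex-4-en-1-yl]phenyl}ethan-1-one, via aryllithium 17 (not isolated)
Conditions: n-BuLi, TMEDA, THF, −20 to 0 °C; then N-methoxy-N-methylacetamide, −78 to 0 °C
Reagents that add atoms: N-methoxy-N-methylacetamide CON(C)C(C)=O
Why: Directed ortho-metalation should take place only at the ring C–H flanked by OMOM and OMe (the two such positions are equivalent), and the Weinreb acetamide then gives the acetophenone without over-addition.

Step 12
Reactants: 19 2,4-dihydroxybenzaldehyde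
Product: 20 2,4-bis(methoxymethoxy)benzaldehyde
Conditions: MOMCl (3 equiv), K2CO3, acetone, reflux
Reagents that add atoms: chloromethyl methyl ether COCCl
Why: Exhaustive MOM protection under forcing carbonate conditions also caps the chelated 2-OH, so the aldehyde stays electrophilic under the basic aldol conditions.

Step 13
Reactants: 18 1-{6-methoxy-2,4-bis(methoxymethoxy)-3-[(2R)-5-methyl-2-(prop-1-en-2-yl)hex-4-en-1-yl]phenyl}ethan-1-one; 20 2,4-bis(methoxymethoxy)benzaldehyde
Product: 22 (2E)-3-[2,4-bis(methoxymethoxy)phenyl]-1-{6-methoxy-2,4-bis(methoxymethoxy)-3-[(2R)-5-methyl-2-(prop-1-en-2-yl)hex-4-en-1-yl]phenyl}prop-2-en-1-one, via aldol adduct 21 (not isolated)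
Conditions: KOH, EtOH/H2O, rt
Reagents that add atoms: none
Why: Claisen–Schmidt condensation of the methyl ketone with the non-enolisable aldehyde, followed by E1cB dehydration, should give the (E)-chalcone; the remote stereocentre has no acidic hydrogen under these conditions.

Step 14
Reactants: 22 (2E)-3-[2,4-bis(methoxymethoxy)phenyl]-1-{6-methoxy-2,4-bis(methoxymethoxy)-3-[(2R)-5-methyl-2-(prop-1-en-2-yl)hex-4-en-1-yl]phenyl}prop-2-en-1-one
Product: 23 kuraridin, (2E)-3-(2,4-dihydroxyphenyl)-1-{2,4-dihydroxy-6-methoxy-3-[(2R)-5-methyl-2-(prop-1-en-2-yl)hex-4-en-1-yl]phenyl}prop-2-en-1-one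
Conditions: 3 M HCl, MeOH, rt to 40 °C, monitored and neutralised as soon as conversion is complete
Reagents that add atoms: none
Why: Acid-catalysed acetal exchange with methanol should remove all four MOM groups, as in related prenylated polyhydroxychalcones, with short exposure to limit acid-induced ring closures.

**Compound list**

1 | 2,4,6-trihydroxybenzaldehyde | O=Cc1c(O)cc(O)cc1O | starting material
2 | 2,6-dihydroxy-4-methoxybenzaldehyde | COc1cc(O)c(C=O)c(O)c1 | intermediate
3 | 2-hydroxy-4-methoxy-6-(methoxymethoxy)benzaldehyde | COCOc1cc(OC)cc(O)c1C=O | intermediate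
4 | 2-(hydroxymethyl)-5-methoxy-3-(methoxymethoxy)phenol (salicyl alcohol) | COCOc1cc(OC)cc(O)c1CO | intermediate
5 | 5-methoxy-3-(methoxymethoxy)-2-{[(4-methylphenyl)sulfonyl]methyl}phenol | COCOc1cc(OC)cc(O)c1CS(=O)(=O)c1ccc(C)cc1 | intermediate
6 | 2-methylbut-3-en-2-ol | C=CC(C)(C)O | starting material
7 | ethyl vinyl ether | C=COCC | starting material
8 | 3-(ethenyloxy)-3-methylbut-1-ene (allyl vinyl ether) | C=COC(C)(C)C=C | intermediate
9 | 5-methylhex-4-enal | CC(C)=CCCC=O | intermediate
10 | (2RS)-2-chloro-5-methylhex-4-enal | CC(C)=CCC(Cl)C=O | intermediate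
11 | 3-methoxy-5-(methoxymethoxy)-6-methylidenecyclohexa-2,4-dien-1-one (o-quinone methide) | C=C1C(=O)C=C(OC)C=C1OCOC | intermediate
12 | (3R)-7-methoxy-5-(methoxymethoxy)-3-(3-methylbut-2-en-1-yl)-3,4-dihydro-2H-chromen-2-one | O=C1[C@H](CC=C(C)C)Cc2c(OCOC)cc(OC)cc2O1 | intermediate
13 | (2R)-2-{[2-hydroxy-4-methoxy-6-(methoxymethoxy)phenyl]methyl}-N-methoxy-N,5-dimethylhex-4-enamide | CON(C)C(=O)[C@H](CC=C(C)C)Cc1c(O)cc(OC)cc1OCOC | intermediate
14 | (2R)-N-methoxy-2-{[4-methoxy-2,6-bis(methoxymethoxy)phenyl]methyl}-N,5-dimethylhex-4-enamide | CON(C)C(=O)[C@H](CC=C(C)C)Cc1c(OCOC)cc(OC)cc1OCOC | intermediate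
15 | (3R)-3-{[4-methoxy-2,6-bis(methoxymethoxy)phenyl]methyl}-6-methylhept-5-en-2-one | CC(=O)[C@H](CC=C(C)C)Cc1c(OCOC)cc(OC)cc1OCOC | intermediate
16 | 5-methoxy-1,3-bis(methoxymethoxy)-2-[(2R)-5-methyl-2-(prop-1-en-2-yl)hex-4-en-1-yl]benzene | C=C(C)[C@H](CC=C(C)C)Cc1c(OCOC)cc(OC)cc1OCOC | intermediate
17 | {6-methoxy-2,4-bis(methoxymethoxy)-3-[(2R)-5-methyl-2-(prop-1-en-2-yl)hex-4-en-1-yl]phenyl}lithium (aryllithium) | C=C(C)[C@H](CC=C(C)C)Cc1c(OCOC)cc(OC)c([Li])c1OCOC | intermediate
18 | 1-{6-methoxy-2,4-bis(methoxymethoxy)-3-[(2R)-5-methyl-2-(prop-1-en-2-yl)hex-4-en-1-yl]phenyl}ethan-1-one | C=C(C)[C@H](CC=C(C)C)Cc1c(OCOC)cc(OC)c(C(C)=O)c1OCOC | intermediate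
19 | 2,4-dihydroxybenzaldehyde | O=Cc1ccc(O)cc1O | starting material
20 | 2,4-bis(methoxymethoxy)benzaldehyde | COCOc1ccc(C=O)c(OCOC)c1 | intermediate
21 | 3-[2,4-bis(methoxymethoxy)phenyl]-3-hydroxy-1-{6-methoxy-2,4-bis(methoxymethoxy)-3-[(2R)-5-methyl-2-(prop-1-en-2-yl)hex-4-en-1-yl]phenyl}propan-1-one (aldol adduct, carbinol epimers) | C=C(C)[C@H](CC=C(C)C)Cc1c(OCOC)cc(OC)c(C(=O)CC(O)c2ccc(OCOC)cc2OCOC)c1OCOC | intermediate
22 | (2E)-3-[2,4-bis(methoxymethoxy)phenyl]-1-{6-methoxy-2,4-bis(methoxymethoxy)-3-[(2R)-5-methyl-2-(prop-1-en-2-yl)hex-4-en-1-yl]phenyl}prop-2-en-1-one | C=C(C)[C@H](CC=C(C)C)Cc1c(OCOC)cc(OC)c(C(=O)/C=C/c2ccc(OCOC)cc2OCOC)c1OCOC | intermediate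
23 | kuraridin | C=C(C)[C@H](CC=C(C)C)Cc1c(O)cc(OC)c(C(=O)/C=C/c2ccc(O)cc2O)c1O | target

**Step count**

Total steps: 14. Longest linear sequence: 11 (steps 1, 2, 3, 6, 7, 8, 9, 10, 11, 13, 14).

**Steps most likely to fail, with fallbacks**

Step 6. The free phenol of 5 may be O-acylated by the acyl azolium before the quinone methide forms, the electron-rich quinone methide may oligomerise by attack of a second arene, and facial control on the enolate may be incomplete. The fallback sets out from 2 and returns at 16, building the side chain on a γ-butyrolactone instead. Compound 2 is bis-protected (MOMCl, NaH, DMF) to 4-methoxy-2,6-bis(methoxymethoxy)benzaldehyde F1. Horner–Wadsworth–Emmons reaction with diethyl (2-oxooxolan-3-yl)phosphonate (KOt-Bu, THF) should give (3E)-3-{[4-methoxy-2,6-bis(methoxymethoxy)phenyl]methylidene}oxolan-2-one F2. Enantioselective hydrogenation of the exocyclic enoate with an iridium/chiral spiro phosphine–oxazoline catalyst under H2 should give (3S)-3-{[4-methoxy-2,6-bis(methoxymethoxy)phenyl]methyl}oxolan-2-one F3. One equivalent of MeLi at −78 °C should stop at (3S)-5-hydroxy-3-{[4-methoxy-2,6-bis(methoxymethoxy)phenyl]methyl}pentan-2-one F4 (in equilibrium with its cyclic hemiketal). Excess Ph3P=CH2 then gives (3S)-3-{[4-methoxy-2,6-bis(methoxymethoxy)phenyl]methyl}-4-methylpent-4-en-1-ol F5. Dess–Martin oxidation gives (3S)-3-{[4-methoxy-2,6-bis(methoxymethoxy)phenyl]methyl}-4-methylpent-4-enal F6, and Wittig reaction with isopropylidenetriphenylphosphorane gives 16.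

Step 3. The highly activated benzylic cation or quinone methide may alkylate a second arene ring (diarylmethane formation) faster than it is trapped by sulfinate. The fallback sets out from 3 and returns at 5 without passing through a free benzylic alcohol under acid. Reductive amination of 3 with dimethylamine and NaBH(OAc)3 should give 2-[(dimethylamino)methyl]-5-methoxy-3-(methoxymethoxy)phenol F7. Quaternisation with MeI gives {[2-hydroxy-4-methoxy-6-(methoxymethoxy)phenyl]methyl}trimethylammonium iodide F8. Heating F8 with excess TolSO2Na in DMF should expel trimethylamine and give 5 by sulfinate capture under neutral conditions.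

Step 14. Under protic acid the isopropenyl or prenyl alkene may close onto a flanking phenol (chroman formation), and the freed chalcone may cyclise to the flavanone or a flavylium ion. The fallback sets out from 22 and returns at 23 by aprotic trans-protection. TESOTf with 2,2'-bipyridyl in CH2Cl2 at 0 °C should exchange each aryl MOM ether for a silyl ether, giving (2E)-3-[2,4-bis(triethylsilyloxy)phenyl]-1-{6-methoxy-3-[(2R)-5-methyl-2-(prop-1-en-2-yl)hex-4-en-1-yl]-2,4-bis(triethylsilyloxy)phenyl}prop-2-en-1-one F9. Buffered fluoride (KF, MeOH, or HF·pyridine/pyridine) should then release 23 without strong acid.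

**Further compounds**

F1 | step 6 | 4-methoxy-2,6-bis(methoxymethoxy)benzaldehyde | COCOc1cc(OC)cc(OCOC)c1C=O
F2 | step 6 | (3E)-3-{[4-methoxy-2,6-bis(methoxymethoxy)phenyl]methylidene}oxolan-2-one | O=C1OCC/C1=C\c1c(OCOC)cc(OC)cc1OCOC
F3 | step 6 | (3S)-3-{[4-methoxy-2,6-bis(methoxymethoxy)phenyl]methyl}oxolan-2-one | O=C1OCC[C@@H]1Cc1c(OCOC)cc(OC)cc1OCOC
F4 | step 6 | (3S)-5-hydroxy-3-{[4-methoxy-2,6-bis(methoxymethoxy)phenyl]methyl}pentan-2-one | CC(=O)[C@H](CCO)Cc1c(OCOC)cc(OC)cc1OCOC
F5 | step 6 | (3S)-3-{[4-methoxy-2,6-bis(methoxymethoxy)phenyl]methyl}-4-methylpent-4-en-1-ol | C=C(C)[C@H](CCO)Cc1c(OCOC)cc(OC)cc1OCOC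
F6 | step 6 | (3S)-3-{[4-methoxy-2,6-bis(methoxymethoxy)phenyl]methyl}-4-methylpent-4-enal | C=C(C)[C@H](CC=O)Cc1c(OCOC)cc(OC)cc1OCOC
F7 | step 3 | 2-[(dimethylamino)methyl]-5-methoxy-3-(methoxymethoxy)phenol | CN(C)Cc1c(O)cc(OC)cc1OCOC
F8 | step 3 | {[2-hydroxy-4-methoxy-6-(methoxymethoxy)phenyl]methyl}trimethylammonium iodide | C[N+](C)(C)Cc1c(O)cc(OC)cc1OCOC.[I-]
F9 | step 14 | (2E)-3-[2,4-bis(triethylsilyloxy)phenyl]-1-{6-methoxy-3-[(2R)-5-methyl-2-(prop-1-en-2-yl)hex-4-en-1-yl]-2,4-bis(triethylsilyloxy)phenyl}prop-2-en-1-one | C=C(C)[C@H](CC=C(C)C)Cc1c(O[Si](CC)(CC)CC)cc(OC)c(C(=O)/C=C/c2ccc(O[Si](CC)(CC)CC)cc2O[Si](CC)(CC)CC)c1O[Si](CC)(CC)CC
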